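## Retrosynthetic overview

1. Target ⇒ TIPS-capped Z-enyne (protodesilylation) ⇒ 6-allyl oxane (Z-selective enyne cross-metathesis).
2. Axial C–Cl ⇒ equatorial secondary alcohol (SN2 inversion).
3. Key bond, CH2–CH= of the (E)-3-bromopent-2-enyl chain ⇒ primary alcohol + (E)-2-bromo-1-iodobut-1-ene, joined under visible light by a nickel/photoredox deoxygenative C(sp3)–C(sp2) coupling.
4. 2,6-trans C-allyl diol ⇒ 1,6-anhydro sugar (ring-opening C-allylation via the oxocarbenium ion) ⇒ levoglucosenone (conjugate hydrobromination, ketone reduction).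
5. Ring order: the single oxane ring is never built; it is the pyranose ring bought in levoglucosenone, and the anhydro ring is opened in the allylation step.

Assumption: the SMILES is taken literally, i.e. ring carbons (2R,3S,5S,6R) with the two side chains trans across the ring oxygen, E bromoalkene, Z enyne; all starting materials and the benzoxazolium salt are bought.

Convention: hexose numbering (C1–C6) is used for the bicyclic compounds 1–3 and 5; names of the monocyclic compounds use oxane numbering.

## Route

Step 1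
Reactants: 1 levoglucosenone
Product: 3 1,6-anhydro-4-bromo-3,4-dideoxy-β-D-ribo-hexopyranose (axial C2–OH; axial C4–Br), via bromo ketone 2 (not isolated)
Conditions: HBr (g, 1.5 equiv), CH2Cl2, −40 to 0 °C; evaporate; Li[HB(s-Bu)3] (L-Selectride, 1.3 equiv), THF, −78 °C; H2O
Reagents that add atoms: hydrogen bromide, Br
Why: Conjugate hydrobromination (hetero-Michael addition) puts bromide on C4 from the face anti to the 1,6-anhydro bridge, the face heteronucleophiles take on this enone, while the α-keto acetal resists HBr; the bulky borohydride then reduces the C2 ketone by equatorial attack, away from the now axial C4–Br, giving the axial (D-ribo) alcohol at −78 °C before β-elimination of HBr can compete.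

Step 2
Reactants: 3 1,6-anhydro-4-bromo-3,4-dideoxy-β-D-ribo-hexopyranose; 4 allyltrimethylsilane
Product: 7 (2R,3R,5S,6R)-5-bromo-6-(hydroxymethyl)-2-(prop-2-en-1-yl)oxan-3-ol, via 2-O-trimethylsilyl ether 5 (not isolated), via bis-trimethylsilyl ether 6 (not isolated)
Conditions: BSTFA (1.2 equiv), MeCN, rt; then 4 (3 equiv), TMSOTf (0.5 equiv), 0 °C to rt; aq. HCl work-up
Reagents that add atoms: none
Why: Lewis-acid opening of the 1,6-anhydro acetal gives the pyranosyl oxocarbenium ion, which the allylsilane attacks axially on the face opposite the C5 side chain (Hosomi–Sakurai C-glycosylation), so the new stereocentre is set 2,6-trans by the bought C5 centre; the acidic work-up removes both TMS ethers.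

Step 3
Reactants: 8 but-1-yne
Product: 9 (E)-2-bromo-1-iodobut-1-ene
Conditions: IBr (1.0 equiv), CH2Cl2, −78 to 0 °C, dark
Reagents that add atoms: iodine monobromide, IBr
Why: Electrophilic anti addition of I–Br to the terminal alkyne, with Markovnikov delivery of bromide to the internal carbon, fixes the E geometry (I and Br trans).

Step 4
Reactants: 7 (2R,3R,5S,6R)-5-bromo-6-(hydroxymethyl)-2-(prop-2-en-1-yl)oxan-3-ol; 9 (E)-2-bromo-1-iodobut-1-ene
Product: 11 (2R,3R,5S,6R)-5-bromo-6-[(2E)-3-bromopent-2-en-1-yl]-2-(prop-2-en-1-yl)oxan-3-ol, via benzoxazoline adduct 10 (not isolated)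
Conditions: 5,7-di-tert-butyl-3-phenyl-1,3-benzoxazol-3-ium tetrafluoroborate (1.05 equiv), pyridine (1.05 equiv), MTBE, rt, 15 min; then 9 (1.5 equiv), Ir[dF(CF3)ppy]2(dtbbpy)PF6 (1 mol%), NiBr2·glyme (5 mol%), dtbbpy (5 mol%), quinuclidine (1.5 equiv), DMA–MTBE, 450 nm LEDs, rt
Reagents that add atoms: none
Why: Proposed new method: the unhindered primary hydroxyl of 7 condenses selectively with the benzoxazolium salt to give aminal 10; the excited iridium photocatalyst oxidises its N-aryl amine, quinuclidine removes the aminal C–H proton, and β-scission of the resulting α-amino radical expels the benzoxazolone and frees the primary carbon radical of the side chain; zerovalent nickel meanwhile inserts into the C–I bond of 9 (much faster than into its hindered internal C–Br or the secondary ring C–Br), the alkenylnickel species captures the radical, and reductive elimination from trivalent nickel forms the CH2–CH= bond with retention of the E geometry, β-bromide loss being disfavoured because Ni and Br sit trans on the alkene; a radical at this carbon avoids the β-alkoxide ring-opening elimination expected of the corresponding organozinc or organolithium, and no stereocentre is formed or touched; the closest known reactions are the nickel/photoredox deoxygenative arylation of NHC-activated alcohols with aryl halides and nickel/photoredox alkyl–alkenyl couplings of simple vinyl halides, neither shown for a 1-iodo-2-bromoalkene or for site-selective use of a diol.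

Step 5
Reactants: 11 (2R,3R,5S,6R)-5-bromo-6-[(2E)-3-bromopent-2-en-1-yl]-2-(prop-2-en-1-yl)oxan-3-ol
Product: 12 (2R,3S,5S,6R)-3-bromo-2-[(2E)-3-bromopent-2-en-1-yl]-5-chloro-6-(prop-2-en-1-yl)oxane
Conditions: CCl4 (3 equiv), P(n-Oct)3 (2 equiv), toluene, 70 °C
Reagents that add atoms: carbon tetrachloride, ClC(Cl)(Cl)Cl
Why: Appel-type deoxychlorination: the alkoxyphosphonium salt of the equatorial alcohol has no anti-periplanar hydrogen for E2 and is displaced by chloride from the axial direction (SN2), so the carbinol centre set in step 1 is inverted to the axial chloride.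

Step 6
Reactants: 13 ethynyltri(propan-2-yl)silane; 14 bromoethene
Product: 15 (but-3-en-1-yn-1-yl)tri(propan-2-yl)silane
Conditions: PdCl2(PPh3)2 (2 mol%), CuI (4 mol%), i-Pr2NH (2 equiv), THF, 0 °C to rt
Reagents that add atoms: none
Why: Sonogashira coupling of a terminal alkyne with vinyl bromide; no stereocentre is formed.

Step 7
Reactants: 12 (2R,3S,5S,6R)-3-bromo-2-[(2E)-3-bromopent-2-en-1-yl]-5-chloro-6-(prop-2-en-1-yl)oxane; 15 (but-3-en-1-yn-1-yl)tri(propan-2-yl)silane
Product: 16 (2R,3S,5S,6R)-3-bromo-2-[(2E)-3-bromopent-2-en-1-yl]-5-chloro-6-[(2Z)-5-[tri(propan-2-yl)silyl]pent-2-en-4-yn-1-yl]oxane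
Conditions: 15 (4 equiv), second-generation Grubbs catalyst (H2IMes)(PCy3)Cl2Ru=CHPh (10 mol%), CH2Cl2, 40 °C
Reagents that add atoms: none
Why: Olefin cross-metathesis of the terminal allyl group with a silyl-capped conjugated enyne, a partner class that is kinetically Z-selective (the slim alkynyl group tolerates the cis arrangement in the ruthenacyclobutane), while the bulky TIPS group suppresses enyne metathesis and the trisubstituted vinyl bromide is inert; this sets the Z alkene.

Step 8
Reactants: 16 (2R,3S,5S,6R)-3-bromo-2-[(2E)-3-bromopent-2-en-1-yl]-5-chloro-6-[(2Z)-5-[tri(propan-2-yl)silyl]pent-2-en-4-yn-1-yl]oxane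
Product: 17 (2R,3S,5S,6R)-3-bromo-2-[(2E)-3-bromopent-2-en-1-yl]-5-chloro-6-[(2Z)-pent-2-en-4-yn-1-yl]oxane (target)
Conditions: TBAF (1.5 equiv), AcOH (1.5 equiv), THF, 0 °C
Reagents that add atoms: none
Why: Fluoride-induced protodesilylation of the alkynylsilane, buffered with acetic acid so that the secondary chloride and bromide are not eliminated; no stereocentre is touched.

## Compound list

1 | levoglucosenone, (1S,5R)-6,8-dioxabicyclo[3.2.1]oct-2-en-4-one | O=C1C=C[C@H]2CO[C@@H]1O2 | starting material
2 | 1,6-anhydro-4-bromo-3,4-dideoxy-β-D-erythro-hexopyranos-2-ulose (C4–Br axial, anti to the anhydro bridge) | O=C1C[C@H](Br)[C@H]2CO[C@@H]1O2 | intermediate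
3 | 1,6-anhydro-4-bromo-3,4-dideoxy-β-D-ribo-hexopyranose (C2–OH and C4–Br both axial, anti to the bridge) | O[C@@H]1C[C@H](Br)[C@H]2CO[C@@H]1O2 | intermediate
4 | allyltrimethylsilane | C=CC[Si](C)(C)C | starting material
5 | 1,6-anhydro-4-bromo-3,4-dideoxy-2-O-trimethylsilyl-β-D-ribo-hexopyranose | C[Si](C)(C)O[C@@H]1C[C@H](Br)[C@H]2CO[C@@H]1O2 | intermediate
6 | bis-trimethylsilyl ether of 7 (both hydroxyls silylated) | C=CC[C@H]1O[C@H](CO[Si](C)(C)C)[C@@H](Br)C[C@H]1O[Si](C)(C)C | intermediate
7 | (2R,3R,5S,6R)-5-bromo-6-(hydroxymethyl)-2-(prop-2-en-1-yl)oxan-3-ol | C=CC[C@H]1O[C@H](CO)[C@@H](Br)C[C@H]1O | intermediate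
8 | but-1-yne | CCC#C | starting material
9 | (E)-2-bromo-1-iodobut-1-ene | CC/C(Br)=C\I | intermediate
10 | 2-alkoxy-5,7-di-tert-butyl-3-phenyl-2,3-dihydro-1,3-benzoxazole adduct of the primary hydroxyl of 7 (aminal carbon as an epimer mixture) | C=CC[C@H]1O[C@H](COC3Oc4c(C(C)(C)C)cc(C(C)(C)C)cc4N3c3ccccc3)[C@@H](Br)C[C@H]1O | intermediate
11 | (2R,3R,5S,6R)-5-bromo-6-[(2E)-3-bromopent-2-en-1-yl]-2-(prop-2-en-1-yl)oxan-3-ol | C=CC[C@H]1O[C@H](C/C=C(/Br)CC)[C@@H](Br)C[C@H]1O | intermediate
12 | (2R,3S,5S,6R)-3-bromo-2-[(2E)-3-bromopent-2-en-1-yl]-5-chloro-6-(prop-2-en-1-yl)oxane | C=CC[C@H]1O[C@H](C/C=C(/Br)CC)[C@@H](Br)C[C@@H]1Cl | intermediate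
13 | ethynyltri(propan-2-yl)silane (TIPS-acetylene) | C#C[Si](C(C)C)(C(C)C)C(C)C | starting material
14 | bromoethene (vinyl bromide) | C=CBr | starting material
15 | (but-3-en-1-yn-1-yl)tri(propan-2-yl)silane | C=CC#C[Si](C(C)C)(C(C)C)C(C)C | intermediate
16 | (2R,3S,5S,6R)-3-bromo-2-[(2E)-3-bromopent-2-en-1-yl]-5-chloro-6-[(2Z)-5-[tri(propan-2-yl)silyl]pent-2-en-4-yn-1-yl]oxane | CC(C)[Si](C(C)C)(C(C)C)C#C/C=C\C[C@H]1O[C@H](C/C=C(/Br)CC)[C@@H](Br)C[C@@H]1Cl | intermediate
17 | (2R,3S,5S,6R)-3-bromo-2-[(2E)-3-bromopent-2-en-1-yl]-5-chloro-6-[(2Z)-pent-2-en-4-yn-1-yl]oxane | C#C/C=C\C[C@H]1O[C@H](C/C=C(/Br)CC)[C@@H](Br)C[C@@H]1Cl | target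

## Step count and risks

Total step count: 8 (six on the main line plus two one-step reagent preparations, steps 3 and 6).
Longest linear sequence: 6 steps from levoglucosenone (steps 1, 2, 4, 5, 7, 8).

The three steps most likely to fail:

Step 4 (the new coupling). Risks: condensation of the secondary hydroxyl as well, nickel insertion into the C–Br bonds of reagent or product, loss of butyne from the alkenylnickel species, or erosion of the E geometry. The fallback sets out from 7 and returns at 11. Selective iodination of the primary alcohol (I2, PPh3, imidazole, THF, 0 °C) gives (2R,3R,5S,6S)-5-bromo-6-(iodomethyl)-2-(prop-2-en-1-yl)oxan-3-ol F1. F1 is then joined to 9 by the established thermal nickel-catalysed reductive cross-electrophile coupling of alkyl iodides with alkenyl halides (NiI2, 4,4'-di-tert-butyl-2,2'-bipyridine, Mn powder, DMA, rt), which also passes through the side-chain radical and keeps the alkene geometry, to give 11.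

Step 7 (cross-metathesis). Risks: an insufficient Z:E ratio or sluggish turnover next to the halogenated ring. The fallback sets out from 12 and returns at 16. Lemieux–Johnson cleavage of the allyl group (OsO4 cat., NaIO4, 2,6-lutidine, dioxane–water; the electron-poor bromoalkene is left alone) gives 2-[(2R,3S,5S,6R)-5-bromo-6-[(2E)-3-bromopent-2-en-1-yl]-3-chlorooxan-2-yl]acetaldehyde F2. Peterson olefination of F2 with lithiated 1,3-bis(triisopropylsilyl)propyne (n-BuLi, THF, −78 °C), a reliably Z-selective enyne synthesis, then gives 16.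

Step 5 (inversion to the axial chloride). Risks: participation of the ring oxygen (retention or ring contraction) or elimination from the alkoxyphosphonium salt. The fallback sets out from 11 and returns at 12. Activation and displacement are separated: ClCH2SO2Cl and pyridine in CH2Cl2 at 0 °C give (2R,3R,5S,6R)-5-bromo-6-[(2E)-3-bromopent-2-en-1-yl]-2-(prop-2-en-1-yl)oxan-3-yl chloromethanesulfonate F3. The isolated sulfonate is then displaced by free chloride (LiCl, DMF, 50 °C) in a clean SN2 reaction to give 12.

Further compounds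
F1 | step 4 | (2R,3R,5S,6S)-5-bromo-6-(iodomethyl)-2-(prop-2-en-1-yl)oxan-3-ol | C=CC[C@H]1O[C@H](CI)[C@@H](Br)C[C@H]1O
F2 | step 7 | 2-[(2R,3S,5S,6R)-5-bromo-6-[(2E)-3-bromopent-2-en-1-yl]-3-chlorooxan-2-yl]acetaldehyde | O=CC[C@H]1O[C@H](C/C=C(/Br)CC)[C@@H](Br)C[C@@H]1Cl
F3 | step 5 | (2R,3R,5S,6R)-5-bromo-6-[(2E)-3-bromopent-2-en-1-yl]-2-(prop-2-en-1-yl)oxan-3-yl chloromethanesulfonate | C=CC[C@H]1O[C@H](C/C=C(/Br)CC)[C@@H](Br)C[C@H]1OS(=O)(=O)CCl
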